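**Retrosynthetic overview**

1. The last disconnection is the biaryl bond between ring B (aryl on tetrahydrofuran C2) and ring C (aryl on tetralin C1). It is made by Suzuki coupling of tetrahydrofuran-half boronate 21 with tetralin-half bromide 34, and four phenolic benzyl ethers are then removed.
2. The strategy rests on the tetrahydrofuran O1–C2–C3–C4–C5: ring B on C2, CH2OH on C3 trans to it, OH on C4 trans to that CH2OH. Read as a lactone with C5 as carbonyl, this is a 5-aryl-3-benzyl butenolide that accepts a CH2 group at C3 and an OH at C4, each anti to its neighbour (step 11).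
3. The same triad recurs as C1–C2–C3 of the tetralin (C2 and C3 have the identical configuration). The tetralin half is therefore made by the same addition–oxidation on the vanillyl butenolide, then lactone opening and acid-induced Friedel–Crafts closure of C1–C8a.
4. Ring order: in the first half the butenolide ring is closed by metathesis and never opened (lactone → lactol → ether). In the second half the butenolide comes first, then the carbocycle. The biaryl bond is formed last.
5. Both butenolides come from one resolved (S)-1-arylallyl alcohol (from 5-bromovanillin), esterified with a 2-benzylacrylic acid (from diethyl malonate and an O-benzylated hydroxymethoxybenzaldehyde).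

Key step: step 11

Remark 1: 3-(benzyloxy)-4-methoxybenzaldehyde (5) and 4-(benzyloxy)-3-methoxybenzaldehyde (22) are taken as catalogue compounds; each is otherwise one benzylation away from isovanillin or vanillin.

Remark 2: compound names use lactone numbering (C2 carbonyl or its CH2, C3 benzyl carbinol, C4 CH2X, C5 aryl), which corresponds to C5, C4, C3, C2 of the tetrahydrofuran as numbered in the overview. Tetralins are numbered from the aryl-bearing carbon (C1).

Remark 3: the lactone is not opened in the tetrahydrofuran half, because a free triol would let the isopropoxysilane exchange with the neighbouring hydroxyls and blur the selective ring closure. Exchange at silicon for fluoride (step 13) or for neighbouring alkoxides (step 23) is harmless, since all such silicon species are oxidised to the same alcohol.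

**Common aryl fragment**

Step 1
Reactants: 1 5-bromovanillin
Product: 2 4-(benzyloxy)-3-bromo-5-methoxybenzaldehyde
Conditions: BnBr, K2CO3, DMF, 60 °C
Reagents that add atoms: benzyl bromide, BrCc1ccccc1
Why: Williamson ether synthesis on the phenoxide; the aldehyde and the aryl bromide are inert to K2CO3.

Step 2
Reactants: 2 4-(benzyloxy)-3-bromo-5-methoxybenzaldehyde
Product: 3 rac-1-[4-(benzyloxy)-3-bromo-5-methoxyphenyl]prop-2-en-1-ol
Conditions: CH2=CHMgBr, THF, −78 → 0 °C; then sat. aq. NH4Cl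
Reagents that add atoms: vinylmagnesium bromide, C=C[Mg]Br
Why: 1,2-addition of a vinyl Grignard reagent to the aldehyde at low temperature, which the aryl bromide and benzyl ether tolerate; the carbinol centre forms racemic and is resolved in step 3.

Step 3
Reactants: 3 rac-1-[4-(benzyloxy)-3-bromo-5-methoxyphenyl]prop-2-en-1-ol
Product: 4 (S)-1-[4-(benzyloxy)-3-bromo-5-methoxyphenyl]prop-2-en-1-ol
Conditions: Ti(OiPr)4 (10 mol %), L-(+)-diisopropyl tartrate (15 mol %), t-BuOOH (0.6 equiv), 4 Å molecular sieves, CH2Cl2, −20 °C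
Reagents that add atoms: none
Why: Sharpless kinetic resolution: the titanium tartrate from L-(+)-diisopropyl tartrate epoxidises the (R)-alcohol faster (oxygen delivered to the alkene face anti to the aryl group), so running slightly past half conversion should return the (S)-alcohol in high ee; this centre is the only source of absolute configuration for both halves.

**Tetrahydrofuran half**

Step 4
Reactants: 5 3-(benzyloxy)-4-methoxybenzaldehyde; 6 diethyl malonate
Product: 7 diethyl 2-[3-(benzyloxy)-4-methoxybenzylidene]malonate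
Conditions: piperidine (cat.), AcOH (cat.), toluene, reflux, Dean–Stark trap
Reagents that add atoms: none
Why: Knoevenagel condensation driven by azeotropic removal of water.

Step 5
Reactants: 7 diethyl 2-[3-(benzyloxy)-4-methoxybenzylidene]malonate
Product: 8 diethyl 2-[3-(benzyloxy)-4-methoxybenzyl]malonate
Conditions: NaBH4, EtOH, 0 °C
Reagents that add atoms: none
Why: Conjugate reduction of the doubly activated alkylidene malonate by borohydride, which spares the esters at 0 °C and, unlike hydrogenation, the benzyl ether.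

Step 6
Reactants: 8 diethyl 2-[3-(benzyloxy)-4-methoxybenzyl]malonate
Product: 9 2-[3-(benzyloxy)-4-methoxybenzyl]malonic acid
Conditions: KOH, EtOH/H2O, reflux; then aq. HCl, 0 °C
Reagents that add atoms: potassium hydroxide, [K+].[OH-]
Why: Saponification of both esters; acidification in the cold avoids premature decarboxylation.

Step 7
Reactants: 9 2-[3-(benzyloxy)-4-methoxybenzyl]malonic acid
Product: 10 2-[3-(benzyloxy)-4-methoxybenzyl]acrylic acid
Conditions: paraformaldehyde, Et2NH, EtOAc, reflux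
Reagents that add atoms: formaldehyde (as paraformaldehyde), C=O
Why: Mannich-type decarboxylative methylenation: the malonic acid condenses with formaldehyde and diethylamine, and the Mannich base loses CO2 and amine to give the 2-substituted acrylic acid.

Step 8
Reactants: 4 (S)-1-[4-(benzyloxy)-3-bromo-5-methoxyphenyl]prop-2-en-1-ol; 10 2-[3-(benzyloxy)-4-methoxybenzyl]acrylic acid
Product: 11 (S)-1-[4-(benzyloxy)-3-bromo-5-methoxyphenyl]allyl 2-[3-(benzyloxy)-4-methoxybenzyl]acrylate
Conditions: EDC·HCl, DMAP (cat.), CH2Cl2, 0 °C → rt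
Reagents that add atoms: none
Why: Carbodiimide (Steglich-type) esterification under neutral conditions acylates the oxygen without touching the ionisable benzylic–allylic C–O bond, so the configuration of 4 is retained.

Step 9
Reactants: 11 (S)-1-[4-(benzyloxy)-3-bromo-5-methoxyphenyl]allyl 2-[3-(benzyloxy)-4-methoxybenzyl]acrylate
Product: 12 (S)-5-[4-(benzyloxy)-3-bromo-5-methoxyphenyl]-3-[3-(benzyloxy)-4-methoxybenzyl]furan-2(5H)-one
Conditions: second-generation Grubbs catalyst (5 mol %), toluene (high dilution), 80 °C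
Reagents that add atoms: none
Why: Ring-closing metathesis between the terminal vinyl group and the 1,1-disubstituted acrylate alkene gives the trisubstituted butenolide with loss of ethylene; the neutral conditions leave the acidic C5–H stereocentre intact.

Step 10
Reactants: 13 (chloromethyl)isopropoxydimethylsilane
Product: 14 (isopropoxydimethylsilyl)methylmagnesium chloride (THF solution, used in steps 11 and 22)
Conditions: Mg turnings, BrCH2CH2Br (cat.), THF, reflux → rt
Reagents that add atoms: magnesium, [Mg]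
Why: Direct insertion of magnesium into the C–Cl bond gives the hydroxymethyl-anion equivalent; the hindered isopropoxy group keeps silicon from being attacked by the Grignard reagent.

Step 11
Reactants: 12 (S)-5-[4-(benzyloxy)-3-bromo-5-methoxyphenyl]-3-[3-(benzyloxy)-4-methoxybenzyl]furan-2(5H)-one; 14 (isopropoxydimethylsilyl)methylmagnesium chloride
Product: 17 (3S,4R,5S)-5-[4-(benzyloxy)-3-bromo-5-methoxyphenyl]-3-[3-(benzyloxy)-4-methoxybenzyl]-3-hydroxy-4-{[isopropoxy(dimethyl)silyl]methyl}dihydrofuran-2(3H)-one, via trimethylsilyl ketene acetal 15 (not isolated), via 3-trimethylsilyloxy lactone 16 (not isolated)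
Conditions: CuBr·SMe2 (10 mol %, monovalent copper), Me3SiCl (3 equiv), 14 (2 equiv, added slowly), THF, −78 °C; then dimethyldioxirane (acetone solution, 3 equiv), −78 → −40 °C; sat. aq. NH4Cl, then citric acid, THF/H2O, 0 °C
Reagents that add atoms: dimethyldioxirane, CC1(C)OO1
Why: The Grignard reagent transmetalates to a monovalent organocopper species that adds 1,4 to the butenolide, Me3SiCl accelerating the addition and trapping the enolate as ketene acetal 15, whose electron-rich C=C is epoxidised by the dioxirane and collapses by silyl shift to the silyloxy lactone 16, desilylated on work-up. The closest known reaction types are the trans-selective copper-catalysed Grignard addition to 5-substituted butenolides with silyl chloride trapping and the Rubottom-type oxidation of silyl ketene acetals. No ring is closed; two skeletal bonds (C4–CH2 and C3–O) and two stereocentres are formed. C4 is set by attack on the butenolide face opposite the C5 aryl group, and C3 by oxygen transfer to the face of the planar ketene acetal opposite the vicinal, bulky CH2SiMe2(OiPr) group, which places OH trans to it and the benzyl group cis. The step needs two successive anti approaches on a flat five-membered ring: the first is secured by the aryl group on the neighbouring carbon, the second by the new C4 substituent being vicinal to C3 while the aryl group on the other face is one atom further away. The slow addition at −78 °C with silyl chloride present keeps the medium effectively non-basic, so the doubly activated C5–H of 12 is not removed and the ee of 4 is carried through.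

Step 12
Reactants: 17 (3S,4R,5S)-5-[4-(benzyloxy)-3-bromo-5-methoxyphenyl]-3-[3-(benzyloxy)-4-methoxybenzyl]-3-hydroxy-4-{[isopropoxy(dimethyl)silyl]methyl}dihydrofuran-2(3H)-one
Product: 18 (3S,4R,5S)-5-[4-(benzyloxy)-3-bromo-5-methoxyphenyl]-3-[3-(benzyloxy)-4-methoxybenzyl]-4-{[isopropoxy(dimethyl)silyl]methyl}tetrahydrofuran-2,3-diol (lactol, both C2 anomers)
Conditions: i-Bu2AlH (3 equiv), CH2Cl2, −78 °C; aq. potassium sodium tartrate
Reagents that add atoms: none
Why: Partial reduction of the lactone by i-Bu2AlH, whose tetrahedral aluminium hemiacetal survives at −78 °C and gives the lactol on work-up (one equivalent is consumed by the tertiary hydroxyl); no existing stereocentre is involved and the anomeric centre is removed in step 13.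

Step 13
Reactants: 18 lactol, (3S,4R,5S)-5-[4-(benzyloxy)-3-bromo-5-methoxyphenyl]-3-[3-(benzyloxy)-4-methoxybenzyl]-4-{[isopropoxy(dimethyl)silyl]methyl}tetrahydrofuran-2,3-diol
Product: 19 (3S,4R,5S)-5-[4-(benzyloxy)-3-bromo-5-methoxyphenyl]-3-[3-(benzyloxy)-4-methoxybenzyl]-4-{[isopropoxy(dimethyl)silyl]methyl}tetrahydrofuran-3-ol (used crude)
Conditions: Et3SiH (5 equiv), BF3·OEt2 (2.5 equiv), CH2Cl2, −78 → −40 °C; Et3N, then aq. NaHCO3
Reagents that add atoms: none
Why: Kraus-type reductive deoxygenation: BF3 ionises the lactol hydroxyl to a cyclic oxocarbenium ion that Et3SiH reduces, so the former carbonyl carbon becomes the ether CH2 without the ring ever opening; the three stereocentres are untouched, and at low temperature the benzylic C5–O bond of the bromo-substituted, doubly ortho-flanked aryl ether is expected to stay intact.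

Step 14
Reactants: 19 (3S,4R,5S)-5-[4-(benzyloxy)-3-bromo-5-methoxyphenyl]-3-[3-(benzyloxy)-4-methoxybenzyl]-4-{[isopropoxy(dimethyl)silyl]methyl}tetrahydrofuran-3-ol
Product: 20 (3S,4R,5S)-5-[4-(benzyloxy)-3-bromo-5-methoxyphenyl]-3-[3-(benzyloxy)-4-methoxybenzyl]-4-(hydroxymethyl)tetrahydrofuran-3-ol
Conditions: KF, KHCO3, 30% H2O2, THF/MeOH, rt
Reagents that add atoms: hydrogen peroxide, OO
Why: Tamao oxidation: fluoride-activated silicon accepts hydroperoxide and the CH2 group migrates from silicon to oxygen, unmasking the hydroxymethyl group; the aryl bromide, the benzyl ethers and the cyclic benzylic ether are inert to buffered H2O2.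

Step 15
Reactants: 20 (3S,4R,5S)-5-[4-(benzyloxy)-3-bromo-5-methoxyphenyl]-3-[3-(benzyloxy)-4-methoxybenzyl]-4-(hydroxymethyl)tetrahydrofuran-3-ol
Product: 21 (3S,4R,5S)-5-[4-(benzyloxy)-3-methoxy-5-(4,4,5,5-tetramethyl-1,3,2-dioxaborolan-2-yl)phenyl]-3-[3-(benzyloxy)-4-methoxybenzyl]-4-(hydroxymethyl)tetrahydrofuran-3-ol
Conditions: bis(pinacolato)diboron, Pd(dppf)Cl2 (5 mol %, divalent palladium precatalyst), KOAc, 1,4-dioxane, 85 °C
Reagents that add atoms: bis(pinacolato)diboron, CC1(C)OB(OC1(C)C)B1OC(C)(C)C(C)(C)O1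
Why: Miyaura borylation of the aryl bromide (oxidative addition to zerovalent palladium formed in the flask, acetate-assisted transmetalation from the diboron); free hydroxyl groups are tolerated.

**Tetralin half**

Step 16
Reactants: 22 4-(benzyloxy)-3-methoxybenzaldehyde; 6 diethyl malonate
Product: 23 diethyl 2-[4-(benzyloxy)-3-methoxybenzylidene]malonate
Conditions: piperidine (cat.), AcOH (cat.), toluene, reflux, Dean–Stark trap
Reagents that add atoms: none
Why: Knoevenagel condensation, as in step 4.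

Step 17
Reactants: 23 diethyl 2-[4-(benzyloxy)-3-methoxybenzylidene]malonate
Product: 24 diethyl 2-[4-(benzyloxy)-3-methoxybenzyl]malonate
Conditions: NaBH4, EtOH, 0 °C
Reagents that add atoms: none
Why: Borohydride conjugate reduction of the alkylidene malonate, as in step 5.

Step 18
Reactants: 24 diethyl 2-[4-(benzyloxy)-3-methoxybenzyl]malonate
Product: 25 2-[4-(benzyloxy)-3-methoxybenzyl]malonic acid
Conditions: KOH, EtOH/H2O, reflux; then aq. HCl, 0 °C
Reagents that add atoms: potassium hydroxide, [K+].[OH-]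
Why: Saponification of both esters, as in step 6.

Step 19
Reactants: 25 2-[4-(benzyloxy)-3-methoxybenzyl]malonic acid
Product: 26 2-[4-(benzyloxy)-3-methoxybenzyl]acrylic acid
Conditions: paraformaldehyde, Et2NH, EtOAc, reflux
Reagents that add atoms: formaldehyde (as paraformaldehyde), C=O
Why: Mannich-type decarboxylative methylenation, as in step 7.

Step 20
Reactants: 4 (S)-1-[4-(benzyloxy)-3-bromo-5-methoxyphenyl]prop-2-en-1-ol; 26 2-[4-(benzyloxy)-3-methoxybenzyl]acrylic acid
Product: 27 (S)-1-[4-(benzyloxy)-3-bromo-5-methoxyphenyl]allyl 2-[4-(benzyloxy)-3-methoxybenzyl]acrylate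
Conditions: EDC·HCl, DMAP (cat.), CH2Cl2, 0 °C → rt
Reagents that add atoms: none
Why: Carbodiimide (Steglich-type) esterification with retention of the carbinol configuration, as in step 8.

Step 21
Reactants: 27 (S)-1-[4-(benzyloxy)-3-bromo-5-methoxyphenyl]allyl 2-[4-(benzyloxy)-3-methoxybenzyl]acrylate
Product: 28 (S)-5-[4-(benzyloxy)-3-bromo-5-methoxyphenyl]-3-[4-(benzyloxy)-3-methoxybenzyl]furan-2(5H)-one
Conditions: second-generation Grubbs catalyst (5 mol %), toluene (high dilution), 80 °C
Reagents that add atoms: none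
Why: Ring-closing metathesis to the trisubstituted butenolide with loss of ethylene, as in step 9.

Step 22
Reactants: 28 (S)-5-[4-(benzyloxy)-3-bromo-5-methoxyphenyl]-3-[4-(benzyloxy)-3-methoxybenzyl]furan-2(5H)-one; 14 (isopropoxydimethylsilyl)methylmagnesium chloride
Product: 31 (3S,4R,5S)-5-[4-(benzyloxy)-3-bromo-5-methoxyphenyl]-3-[4-(benzyloxy)-3-methoxybenzyl]-3-hydroxy-4-{[isopropoxy(dimethyl)silyl]methyl}dihydrofuran-2(3H)-one, via trimethylsilyl ketene acetal 29 (not isolated), via 3-trimethylsilyloxy lactone 30 (not isolated)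
Conditions: CuBr·SMe2 (10 mol %, monovalent copper), Me3SiCl (3 equiv), 14 (2 equiv, added slowly), THF, −78 °C; then dimethyldioxirane (acetone solution, 3 equiv), −78 → −40 °C; sat. aq. NH4Cl, then citric acid, THF/H2O, 0 °C
Reagents that add atoms: dimethyldioxirane, CC1(C)OO1
Why: The same copper-catalysed anti conjugate addition with silyl trapping and Rubottom-type dioxirane oxidation as in step 11, with the same control: CH2Si enters anti to the C5 aryl group and oxygen anti to the new C4 substituent.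

Step 23
Reactants: 31 (3S,4R,5S)-5-[4-(benzyloxy)-3-bromo-5-methoxyphenyl]-3-[4-(benzyloxy)-3-methoxybenzyl]-3-hydroxy-4-{[isopropoxy(dimethyl)silyl]methyl}dihydrofuran-2(3H)-one
Product: 33 (2S,3R,4S)-4-[4-(benzyloxy)-3-bromo-5-methoxyphenyl]-2-[4-(benzyloxy)-3-methoxybenzyl]-3-(hydroxymethyl)butane-1,2,4-triol, via silyl triol 32 (not isolated)
Conditions: LiBH4, THF, 0 °C → rt; then MeOH, KF, KHCO3, 30% H2O2, rt
Reagents that add atoms: hydrogen peroxide, OO
Why: LiBH4 reduces the lactone to the 1,4-diol without touching the aryl bromide, and Tamao oxidation in the same pot converts every silicon species present (isopropoxysilane or siloxanes formed by exchange with the new alkoxides) into the primary alcohol; no stereocentre is involved.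

Step 24
Reactants: 33 (2S,3R,4S)-4-[4-(benzyloxy)-3-bromo-5-methoxyphenyl]-2-[4-(benzyloxy)-3-methoxybenzyl]-3-(hydroxymethyl)butane-1,2,4-triol
Product: 34 (1S,2S,3S)-7-(benzyloxy)-1-[4-(benzyloxy)-3-bromo-5-methoxyphenyl]-2,3-bis(hydroxymethyl)-6-methoxy-1,2,3,4-tetrahydronaphthalen-3-ol
Conditions: TsOH·H2O (10 mol %), (CF3)2CHOH/CH2Cl2, 0 °C → rt
Reagents that add atoms: none
Why: Dehydrative intramolecular Friedel–Crafts alkylation of the aryltetralin-lignan type: the benzylic alcohol ionises and the cation is attacked by the benzyl arene para to its methoxy group to close the six-membered ring; the old benzylic centre is erased and C1 is reset trans to the C2 CH2OH (aryl pseudo-equatorial in the half-chair), while reversible capture of the cation by the primary hydroxyl as a cyclic ether only delays the irreversible C–C bond formation.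

**Union and deprotection**

Step 25
Reactants: 21 tetrahydrofuran-half pinacol boronate; 34 tetralin-half bromide
Product: 35 (3S,4R,5S)-5-{4-(benzyloxy)-3-[2-(benzyloxy)-5-((1S,2S,3S)-7-(benzyloxy)-3-hydroxy-2,3-bis(hydroxymethyl)-6-methoxy-1,2,3,4-tetrahydronaphthalen-1-yl)-3-methoxyphenyl]-5-methoxyphenyl}-3-[3-(benzyloxy)-4-methoxybenzyl]-4-(hydroxymethyl)tetrahydrofuran-3-ol (tetra-O-benzyl ether of the target)
Conditions: Pd(OAc)2 (5 mol %, divalent palladium), SPhos (10 mol %), K3PO4, 1,4-dioxane/H2O, 80 °C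
Reagents that add atoms: none
Why: Suzuki–Miyaura cross-coupling: the electron-rich biaryl phosphine lets zerovalent palladium insert into the ortho-alkoxy aryl bromide and couple the ortho-alkoxy boronate, the new biaryl carries only one ortho substituent on each ring, and free hydroxyl groups are compatible with the aqueous phosphate base.

Step 26
Reactants: 35 tetra-O-benzyl ether of the target
Product: 36 CNP0252244.1, (3S,4R,5S)-5-{4-hydroxy-3-[2-hydroxy-5-((1S,2S,3S)-3,7-dihydroxy-2,3-bis(hydroxymethyl)-6-methoxy-1,2,3,4-tetrahydronaphthalen-1-yl)-3-methoxyphenyl]-5-methoxyphenyl}-3-(3-hydroxy-4-methoxybenzyl)-4-(hydroxymethyl)tetrahydrofuran-3-ol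
Conditions: H2 (1 atm), Pd/C (10 wt % palladium metal on carbon), EtOAc/MeOH, rt, stopped when debenzylation is complete
Reagents that add atoms: none
Why: Hydrogenolysis of the four aryl benzyl ethers, which is much faster than cleavage of the cyclic benzylic C–O bond of the tetrahydrofuran; no stereocentre is affected.

**Compound list**

1 | 5-bromovanillin | COc1cc(C=O)cc(Br)c1O | starting material
2 | 4-(benzyloxy)-3-bromo-5-methoxybenzaldehyde | COc1cc(C=O)cc(Br)c1OCc1ccccc1 | intermediate
3 | rac-1-[4-(benzyloxy)-3-bromo-5-methoxyphenyl]prop-2-en-1-ol | C=CC(O)c1cc(OC)c(OCc2ccccc2)c(Br)c1 | intermediate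
4 | (S)-1-[4-(benzyloxy)-3-bromo-5-methoxyphenyl]prop-2-en-1-ol | C=C[C@H](O)c1cc(OC)c(OCc2ccccc2)c(Br)c1 | intermediate
5 | 3-(benzyloxy)-4-methoxybenzaldehyde | COc1ccc(C=O)cc1OCc1ccccc1 | starting material
6 | diethyl malonate | CCOC(=O)CC(=O)OCC | starting material
7 | diethyl 2-[3-(benzyloxy)-4-methoxybenzylidene]malonate | CCOC(=O)C(=Cc1ccc(OC)c(OCc2ccccc2)c1)C(=O)OCC | intermediate
8 | diethyl 2-[3-(benzyloxy)-4-methoxybenzyl]malonate | CCOC(=O)C(Cc1ccc(OC)c(OCc2ccccc2)c1)C(=O)OCC | intermediate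
9 | 2-[3-(benzyloxy)-4-methoxybenzyl]malonic acid | OC(=O)C(Cc1ccc(OC)c(OCc2ccccc2)c1)C(=O)O | intermediate
10 | 2-[3-(benzyloxy)-4-methoxybenzyl]acrylic acid | C=C(Cc1ccc(OC)c(OCc2ccccc2)c1)C(=O)O | intermediate
11 | (S)-1-[4-(benzyloxy)-3-bromo-5-methoxyphenyl]allyl 2-[3-(benzyloxy)-4-methoxybenzyl]acrylate | C=C(Cc1ccc(OC)c(OCc2ccccc2)c1)C(=O)O[C@@H](C=C)c1cc(OC)c(OCc2ccccc2)c(Br)c1 | intermediate
12 | (S)-5-[4-(benzyloxy)-3-bromo-5-methoxyphenyl]-3-[3-(benzyloxy)-4-methoxybenzyl]furan-2(5H)-one | COc1ccc(CC2=C[C@@H](c3cc(OC)c(OCc4ccccc4)c(Br)c3)OC2=O)cc1OCc1ccccc1 | intermediate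
13 | (chloromethyl)isopropoxydimethylsilane | CC(C)O[Si](C)(C)CCl | starting material
14 | (isopropoxydimethylsilyl)methylmagnesium chloride | CC(C)O[Si](C)(C)C[Mg]Cl | intermediate
15 | (4S,5S)-5-[4-(benzyloxy)-3-bromo-5-methoxyphenyl]-3-[3-(benzyloxy)-4-methoxybenzyl]-4-{[isopropoxy(dimethyl)silyl]methyl}-2-(trimethylsilyloxy)-4,5-dihydrofuran | COc1ccc(CC2=C(O[Si](C)(C)C)O[C@H](c3cc(OC)c(OCc4ccccc4)c(Br)c3)[C@H]2C[Si](C)(C)OC(C)C)cc1OCc1ccccc1 | intermediate
16 | (3S,4R,5S)-5-[4-(benzyloxy)-3-bromo-5-methoxyphenyl]-3-[3-(benzyloxy)-4-methoxybenzyl]-4-{[isopropoxy(dimethyl)silyl]methyl}-3-(trimethylsilyloxy)dihydrofuran-2(3H)-one | COc1ccc(C[C@@]2(O[Si](C)(C)C)C(=O)O[C@H](c3cc(OC)c(OCc4ccccc4)c(Br)c3)[C@H]2C[Si](C)(C)OC(C)C)cc1OCc1ccccc1 | intermediate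
17 | (3S,4R,5S)-5-[4-(benzyloxy)-3-bromo-5-methoxyphenyl]-3-[3-(benzyloxy)-4-methoxybenzyl]-3-hydroxy-4-{[isopropoxy(dimethyl)silyl]methyl}dihydrofuran-2(3H)-one | COc1ccc(C[C@@]2(O)C(=O)O[C@H](c3cc(OC)c(OCc4ccccc4)c(Br)c3)[C@H]2C[Si](C)(C)OC(C)C)cc1OCc1ccccc1 | intermediate
18 | (3S,4R,5S)-5-[4-(benzyloxy)-3-bromo-5-methoxyphenyl]-3-[3-(benzyloxy)-4-methoxybenzyl]-4-{[isopropoxy(dimethyl)silyl]methyl}tetrahydrofuran-2,3-diol (both C2 anomers) | COc1ccc(C[C@@]2(O)C(O)O[C@H](c3cc(OC)c(OCc4ccccc4)c(Br)c3)[C@H]2C[Si](C)(C)OC(C)C)cc1OCc1ccccc1 | intermediate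
19 | (3S,4R,5S)-5-[4-(benzyloxy)-3-bromo-5-methoxyphenyl]-3-[3-(benzyloxy)-4-methoxybenzyl]-4-{[isopropoxy(dimethyl)silyl]methyl}tetrahydrofuran-3-ol | COc1ccc(C[C@@]2(O)CO[C@H](c3cc(OC)c(OCc4ccccc4)c(Br)c3)[C@H]2C[Si](C)(C)OC(C)C)cc1OCc1ccccc1 | intermediate
20 | (3S,4R,5S)-5-[4-(benzyloxy)-3-bromo-5-methoxyphenyl]-3-[3-(benzyloxy)-4-methoxybenzyl]-4-(hydroxymethyl)tetrahydrofuran-3-ol | COc1ccc(C[C@@]2(O)CO[C@H](c3cc(OC)c(OCc4ccccc4)c(Br)c3)[C@H]2CO)cc1OCc1ccccc1 | intermediate
21 | (3S,4R,5S)-5-[4-(benzyloxy)-3-methoxy-5-(4,4,5,5-tetramethyl-1,3,2-dioxaborolan-2-yl)phenyl]-3-[3-(benzyloxy)-4-methoxybenzyl]-4-(hydroxymethyl)tetrahydrofuran-3-ol | COc1ccc(C[C@@]2(O)CO[C@H](c3cc(OC)c(OCc4ccccc4)c(B4OC(C)(C)C(C)(C)O4)c3)[C@H]2CO)cc1OCc1ccccc1 | intermediate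
22 | 4-(benzyloxy)-3-methoxybenzaldehyde | COc1cc(C=O)ccc1OCc1ccccc1 | starting material
23 | diethyl 2-[4-(benzyloxy)-3-methoxybenzylidene]malonate | CCOC(=O)C(=Cc1ccc(OCc2ccccc2)c(OC)c1)C(=O)OCC | intermediate
24 | diethyl 2-[4-(benzyloxy)-3-methoxybenzyl]malonate | CCOC(=O)C(Cc1ccc(OCc2ccccc2)c(OC)c1)C(=O)OCC | intermediate
25 | 2-[4-(benzyloxy)-3-methoxybenzyl]malonic acid | OC(=O)C(Cc1ccc(OCc2ccccc2)c(OC)c1)C(=O)O | intermediate
26 | 2-[4-(benzyloxy)-3-methoxybenzyl]acrylic acid | C=C(Cc1ccc(OCc2ccccc2)c(OC)c1)C(=O)O | intermediate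
27 | (S)-1-[4-(benzyloxy)-3-bromo-5-methoxyphenyl]allyl 2-[4-(benzyloxy)-3-methoxybenzyl]acrylate | C=C(Cc1ccc(OCc2ccccc2)c(OC)c1)C(=O)O[C@@H](C=C)c1cc(OC)c(OCc2ccccc2)c(Br)c1 | intermediate
28 | (S)-5-[4-(benzyloxy)-3-bromo-5-methoxyphenyl]-3-[4-(benzyloxy)-3-methoxybenzyl]furan-2(5H)-one | COc1cc(CC2=C[C@@H](c3cc(OC)c(OCc4ccccc4)c(Br)c3)OC2=O)ccc1OCc1ccccc1 | intermediate
29 | (4S,5S)-5-[4-(benzyloxy)-3-bromo-5-methoxyphenyl]-3-[4-(benzyloxy)-3-methoxybenzyl]-4-{[isopropoxy(dimethyl)silyl]methyl}-2-(trimethylsilyloxy)-4,5-dihydrofuran | COc1cc(CC2=C(O[Si](C)(C)C)O[C@H](c3cc(OC)c(OCc4ccccc4)c(Br)c3)[C@H]2C[Si](C)(C)OC(C)C)ccc1OCc1ccccc1 | intermediate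
30 | (3S,4R,5S)-5-[4-(benzyloxy)-3-bromo-5-methoxyphenyl]-3-[4-(benzyloxy)-3-methoxybenzyl]-4-{[isopropoxy(dimethyl)silyl]methyl}-3-(trimethylsilyloxy)dihydrofuran-2(3H)-one | COc1cc(C[C@@]2(O[Si](C)(C)C)C(=O)O[C@H](c3cc(OC)c(OCc4ccccc4)c(Br)c3)[C@H]2C[Si](C)(C)OC(C)C)ccc1OCc1ccccc1 | intermediate
31 | (3S,4R,5S)-5-[4-(benzyloxy)-3-bromo-5-methoxyphenyl]-3-[4-(benzyloxy)-3-methoxybenzyl]-3-hydroxy-4-{[isopropoxy(dimethyl)silyl]methyl}dihydrofuran-2(3H)-one | COc1cc(C[C@@]2(O)C(=O)O[C@H](c3cc(OC)c(OCc4ccccc4)c(Br)c3)[C@H]2C[Si](C)(C)OC(C)C)ccc1OCc1ccccc1 | intermediate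
32 | (2S,3R,4S)-4-[4-(benzyloxy)-3-bromo-5-methoxyphenyl]-2-[4-(benzyloxy)-3-methoxybenzyl]-3-{[isopropoxy(dimethyl)silyl]methyl}butane-1,2,4-triol | COc1cc(C[C@@](O)(CO)[C@H](C[Si](C)(C)OC(C)C)[C@H](O)c2cc(OC)c(OCc3ccccc3)c(Br)c2)ccc1OCc1ccccc1 | intermediate
33 | (2S,3R,4S)-4-[4-(benzyloxy)-3-bromo-5-methoxyphenyl]-2-[4-(benzyloxy)-3-methoxybenzyl]-3-(hydroxymethyl)butane-1,2,4-triol | COc1cc(C[C@@](O)(CO)[C@H](CO)[C@H](O)c2cc(OC)c(OCc3ccccc3)c(Br)c2)ccc1OCc1ccccc1 | intermediate
34 | (1S,2S,3S)-7-(benzyloxy)-1-[4-(benzyloxy)-3-bromo-5-methoxyphenyl]-2,3-bis(hydroxymethyl)-6-methoxy-1,2,3,4-tetrahydronaphthalen-3-ol | COc1cc([C@H]2c3cc(OCc4ccccc4)c(OC)cc3C[C@@](O)(CO)[C@@H]2CO)cc(Br)c1OCc1ccccc1 | intermediate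
35 | tetra-O-benzyl ether of the target (name as in step 25) | COc1ccc(C[C@@]2(O)CO[C@H](c3cc(OC)c(OCc4ccccc4)c(-c4cc([C@H]5c6cc(OCc7ccccc7)c(OC)cc6C[C@@](O)(CO)[C@@H]5CO)cc(OC)c4OCc4ccccc4)c3)[C@H]2CO)cc1OCc1ccccc1 | intermediate
36 | CNP0252244.1 (name as in step 26) | COc1ccc(C[C@@]2(O)CO[C@H](c3cc(OC)c(O)c(-c4cc([C@H]5c6cc(O)c(OC)cc6C[C@@](O)(CO)[C@@H]5CO)cc(OC)c4O)c3)[C@H]2CO)cc1O | target

**Step count**

Total step count: 26.
Longest linear sequence: 13 steps (steps 4–9, 11–15, 25 and 26, from 3-(benzyloxy)-4-methoxybenzaldehyde).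

**Three steps most likely to fail**

1. Step 11 (and step 22, the same reaction on 28). Oxygen transfer may lose facial selectivity, because the C5 aryl group sits on the face that the oxidant must use. The dioxirane may also be destroyed by the copper and magnesium salts before it meets the ketene acetal, and adventitious hydrolysis of the ketene acetal would leave unhydroxylated lactone. The fallback uncouples the two bond formations. From 12 the same copper-catalysed addition is quenched with aqueous NH4Cl to give the 4,5-trans lactone F1 as a mixture at C3, which is irrelevant. F1 is then deprotonated separately (KHMDS, THF, −78 °C) and the potassium enolate is hydroxylated with a bulky N-sulfonyloxaziridine (2-(phenylsulfonyl)-3-phenyloxaziridine, or the matched enantiomer of (camphorsulfonyl)oxaziridine if reagent control is needed). Such an oxidant responds more strongly to the vicinal C4 substituent, and the route is rejoined at 17. The same detour from 28 passes through the vanillyl lactone F2 and rejoins at 31.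

2. Step 13. The Lewis acid may ionise the benzylic C5–O bond in competition with the lactol C–O bond, which would lead to epimerisation at C5, Friedel–Crafts closure onto the benzyl arene or loss of the silylmethyl group. The reduction may also stall because the oxocarbenium ion is destabilised by the neighbouring carbinol. The fallback opens the lactone and re-closes the ether by substitution, with silicon carried in a form that cannot exchange with hydroxyls.
   - From 12, the addition–oxidation of step 11 is run with (benzyldimethylsilyl)methylmagnesium chloride F3 (from commercial benzyl(chloromethyl)dimethylsilane and magnesium). It passes through the trimethylsilyl ketene acetal F4 and the 3-trimethylsilyloxy lactone F5 to the benzyldimethylsilyl lactone F6.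
   - LiBH4 gives the triol F7, and TsCl, pyridine and DMAP sulfonylate only the primary hydroxyl to give the primary tosylate F8.
   - On treatment with t-BuOK in THF, F8 is displaced by the benzylic hydroxyl (5-exo-tet, no bond to a stereocentre broken) to give the tetrahydrofuran F9. The epoxide that the tertiary alkoxide may form first is opened at its CH2 by the same hydroxyl and gives the same ether.
   - TBAF followed by KHCO3 and H2O2 in MeOH (benzyl–silicon cleavage, then Tamao oxidation) rejoins the route at 20.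

3. Step 24. Ionisation of the benzylic alcohol next to the bromo-substituted ring may be sluggish, so that material rests at the reversible cyclic ether. Forcing the acid would then risk loss of benzyl ethers or a pinacol-type rearrangement of the tertiary 1,2-diol. The fallback changes the leaving group and caps the hydroxyls. From 33, Ac2O, pyridine and DMAP give the triacetate F10 (both primary hydroxyls and the benzylic hydroxyl acetylated, tertiary hydroxyl free). In F10 the cation can no longer be captured by oxygen, and the benzylic acetate is a better nucleofuge. Sc(OTf)3 (catalytic, trivalent scandium) in CH2Cl2/MeNO2 should close the ring to the tetralin diacetate F11, and K2CO3 in MeOH rejoins the route at 34.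

**Further compounds**

F1 | step 11 | (4S,5S)-5-[4-(benzyloxy)-3-bromo-5-methoxyphenyl]-3-[3-(benzyloxy)-4-methoxybenzyl]-4-{[isopropoxy(dimethyl)silyl]methyl}dihydrofuran-2(3H)-one (mixture at C3) | COc1ccc(CC2C(=O)O[C@H](c3cc(OC)c(OCc4ccccc4)c(Br)c3)[C@H]2C[Si](C)(C)OC(C)C)cc1OCc1ccccc1
F2 | step 22 | (4S,5S)-5-[4-(benzyloxy)-3-bromo-5-methoxyphenyl]-3-[4-(benzyloxy)-3-methoxybenzyl]-4-{[isopropoxy(dimethyl)silyl]methyl}dihydrofuran-2(3H)-one (mixture at C3) | COc1cc(CC2C(=O)O[C@H](c3cc(OC)c(OCc4ccccc4)c(Br)c3)[C@H]2C[Si](C)(C)OC(C)C)ccc1OCc1ccccc1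
F3 | step 13 | (benzyldimethylsilyl)methylmagnesium chloride | C[Si](C)(Cc1ccccc1)C[Mg]Cl
F4 | step 13 | (4S,5S)-4-{[benzyl(dimethyl)silyl]methyl}-5-[4-(benzyloxy)-3-bromo-5-methoxyphenyl]-3-[3-(benzyloxy)-4-methoxybenzyl]-2-(trimethylsilyloxy)-4,5-dihydrofuran | COc1ccc(CC2=C(O[Si](C)(C)C)O[C@H](c3cc(OC)c(OCc4ccccc4)c(Br)c3)[C@H]2C[Si](C)(C)Cc2ccccc2)cc1OCc1ccccc1
F5 | step 13 | (3S,4R,5S)-4-{[benzyl(dimethyl)silyl]methyl}-5-[4-(benzyloxy)-3-bromo-5-methoxyphenyl]-3-[3-(benzyloxy)-4-methoxybenzyl]-3-(trimethylsilyloxy)dihydrofuran-2(3H)-one | COc1ccc(C[C@@]2(O[Si](C)(C)C)C(=O)O[C@H](c3cc(OC)c(OCc4ccccc4)c(Br)c3)[C@H]2C[Si](C)(C)Cc2ccccc2)cc1OCc1ccccc1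
F6 | step 13 | (3S,4R,5S)-4-{[benzyl(dimethyl)silyl]methyl}-5-[4-(benzyloxy)-3-bromo-5-methoxyphenyl]-3-[3-(benzyloxy)-4-methoxybenzyl]-3-hydroxydihydrofuran-2(3H)-one | COc1ccc(C[C@@]2(O)C(=O)O[C@H](c3cc(OC)c(OCc4ccccc4)c(Br)c3)[C@H]2C[Si](C)(C)Cc2ccccc2)cc1OCc1ccccc1
F7 | step 13 | (2S,3R,4S)-3-{[benzyl(dimethyl)silyl]methyl}-4-[4-(benzyloxy)-3-bromo-5-methoxyphenyl]-2-[3-(benzyloxy)-4-methoxybenzyl]butane-1,2,4-triol | COc1ccc(C[C@@](O)(CO)[C@H](C[Si](C)(C)Cc2ccccc2)[C@H](O)c2cc(OC)c(OCc3ccccc3)c(Br)c2)cc1OCc1ccccc1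
F8 | step 13 | 1-O-(p-toluenesulfonyl) derivative of F7 (primary tosylate) | COc1ccc(C[C@@](O)(COS(=O)(=O)c2ccc(C)cc2)[C@H](C[Si](C)(C)Cc2ccccc2)[C@H](O)c2cc(OC)c(OCc3ccccc3)c(Br)c2)cc1OCc1ccccc1
F9 | step 13 | (3S,4R,5S)-4-{[benzyl(dimethyl)silyl]methyl}-5-[4-(benzyloxy)-3-bromo-5-methoxyphenyl]-3-[3-(benzyloxy)-4-methoxybenzyl]tetrahydrofuran-3-ol | COc1ccc(C[C@@]2(O)CO[C@H](c3cc(OC)c(OCc4ccccc4)c(Br)c3)[C@H]2C[Si](C)(C)Cc2ccccc2)cc1OCc1ccccc1
F10 | step 24 | triacetate of 33 (acetates on both primary hydroxyls and on the benzylic hydroxyl, tertiary hydroxyl free) | COc1cc(C[C@@](O)(COC(C)=O)[C@H](COC(C)=O)[C@H](OC(C)=O)c2cc(OC)c(OCc3ccccc3)c(Br)c2)ccc1OCc1ccccc1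
F11 | step 24 | diacetate of 34 (both CH2OH groups acetylated, tertiary hydroxyl free) | COc1cc([C@H]2c3cc(OCc4ccccc4)c(OC)cc3C[C@@](O)(COC(C)=O)[C@@H]2COC(C)=O)cc(Br)c1OCc1ccccc1
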